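## Retrosynthetic overview

1. The last operation is acid removal of seven MOM ethers. Before it, the dihydrofuran ring (O1–C2–C3–C3a–C7a) is closed last by a formal [4+1] annulation that makes C2–C3 and O1–C2 and sets both stereocentres.
2. Enabling feature: C3 is a benzhydryl carbon bonded to C3a, which is ortho to the oxygen-bearing C7a, and it also carries a 4-oxygenated phenyl ring. O1=C7a–C3a=C3 is therefore a latent o-quinone methide, O1 is the built-in nucleophile, and C2 can arrive as a benzylic sulfonium-ylide carbon carrying the resorcinol ring.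
3. The quinone-methide precursor (benzhydryl sulfone 19) comes from flavone phenol 14 by ortho-formylation, aryl Grignard addition and sulfinate exchange.
4. The 3-methoxyflavone comes from acetophenone 7 and aldehyde 10 by Claisen–Schmidt condensation, Algar–Flynn–Oyamada cyclisation and O-methylation. The 6-methyl pattern is fixed by making the cyclising phenol through C–H borylation/oxidation of 2-methylresorcinol bis-MOM ether.
5. Ring order: benzene rings A and B are bought; the pyranone ring closes in step 9; the dihydrofuran ring closes in step 19.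

Key step: step 19

Assumption: (1R,4R,5R)-isothiocineole 24 is taken as the commercial enantiomer whose benzyl ylides give (R,R)-trans-epoxides from aldehydes; the sense of induction in step 19 is assigned by that analogy, and the enantiomeric sulfide would be used if the sense proved opposite.

## Route

Step 1
Reactants: 1 2-methylbenzene-1,3-diol (2-methylresorcinol)
Product: 2 1,3-bis(methoxymethoxy)-2-methylbenzene
Conditions: NaH (2.4 equiv), MOMCl (2.4 equiv), DMF, 0 °C to rt
Reagents that add atoms: chloromethyl methyl ether, COCCl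
Why: Williamson-type O-alkylation of both phenoxides; MOM survives every later basic and organometallic step and leaves under the mild acid of step 20.

Step 2
Reactants: 2 1,3-bis(methoxymethoxy)-2-methylbenzene
Product: 4 3,5-bis(methoxymethoxy)-4-methylphenol, via arylboronate 3 (not isolated)
Conditions: [Ir(OMe)(cod)]2 (1.5 mol%), dtbpy (3 mol%), B2pin2 (1.0 equiv), THF, 80 °C; then aq. NaOH, 30% H2O2, 0 °C to rt
Reagents that add atoms: hydrogen peroxide, OO
Why: Sterically governed iridium-catalysed C–H borylation should take the only ring C–H with no ortho neighbour (para to the methyl), and boronate oxidation then gives a phenol flanked by two C–H, which will become the pyranone oxygen and so fixes the 6-methyl (not 8-methyl) pattern.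

Step 3
Reactants: 4 3,5-bis(methoxymethoxy)-4-methylphenol
Product: 5 6-hydroxy-2,4-bis(methoxymethoxy)-3-methylbenzaldehyde
Conditions: MgCl2 (2 equiv), Et3N (4 equiv), (CH2O)n (6 equiv), MeCN, reflux
Reagents that add atoms: paraformaldehyde (as formaldehyde), C=O
Why: Magnesium-phenoxide-directed ortho-formylation (Casiraghi–Skattebøl) is ortho-specific and non-acidic, and the two ortho positions are equivalent by symmetry.

Step 4
Reactants: 5 6-hydroxy-2,4-bis(methoxymethoxy)-3-methylbenzaldehyde
Product: 6 2-(1-hydroxyethyl)-3,5-bis(methoxymethoxy)-4-methylphenol (racemic)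
Conditions: MeMgBr (3 equiv), THF, 0 °C; aq. NH4Cl
Reagents that add atoms: methylmagnesium bromide, C[Mg]Br
Why: Grignard addition to the aldehyde after the first equivalent has deprotonated the phenol; the new stereocentre is destroyed in step 5.

Step 5
Reactants: 6 2-(1-hydroxyethyl)-3,5-bis(methoxymethoxy)-4-methylphenol
Product: 7 1-[6-hydroxy-2,4-bis(methoxymethoxy)-3-methylphenyl]ethan-1-one
Conditions: activated MnO2 (15 equiv), CH2Cl2, rt
Reagents that add atoms: none
Why: MnO2 oxidation of an electron-rich benzylic alcohol is neutral and should leave the phenol and the MOM ethers untouched.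

Step 6
Reactants: 8 2,4,5-trihydroxybenzaldehyde
Product: 9 4-(benzyloxy)-2,5-dihydroxybenzaldehyde
Conditions: BnBr (1.05 equiv), NaHCO3 (1.2 equiv), NaI (cat.), DMF, 40 °C, argon
Reagents that add atoms: benzyl bromide, BrCc1ccccc1
Why: Williamson mono-alkylation under weak base should go to the most acidic phenol, the 4-OH para to the formyl group (the 2-OH is hydrogen-bonded, the 5-OH is meta), which marks the oxygen that later becomes O1 of the dihydrofuran.

Step 7
Reactants: 9 4-(benzyloxy)-2,5-dihydroxybenzaldehyde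
Product: 10 4-(benzyloxy)-2,5-bis(methoxymethoxy)benzaldehyde
Conditions: MOMCl (4 equiv), i-Pr2NEt (5 equiv), CH2Cl2, 0 °C to reflux
Reagents that add atoms: chloromethyl methyl ether, COCCl
Why: O-alkylation of the two remaining phenols with an acetal chloride under amine base, which tolerates the non-enolisable aldehyde.

Step 8
Reactants: 7 1-[6-hydroxy-2,4-bis(methoxymethoxy)-3-methylphenyl]ethan-1-one; 10 4-(benzyloxy)-2,5-bis(methoxymethoxy)benzaldehyde
Product: 11 (E)-3-[4-(benzyloxy)-2,5-bis(methoxymethoxy)phenyl]-1-[6-hydroxy-2,4-bis(methoxymethoxy)-3-methylphenyl]prop-2-en-1-one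
Conditions: 50% aq. KOH, EtOH, rt, 48 h
Reagents that add atoms: none
Why: Claisen–Schmidt aldol condensation of the methyl ketone with the non-enolisable aldehyde; E1cB dehydration gives the E-enone.

Step 9
Reactants: 11 the (E)-chalcone
Product: 12 2-[4-(benzyloxy)-2,5-bis(methoxymethoxy)phenyl]-3-hydroxy-5,7-bis(methoxymethoxy)-6-methyl-4H-chromen-4-one
Conditions: 30% H2O2 (5 equiv), 2 M NaOH, MeOH/THF, 0 °C to rt
Reagents that add atoms: hydrogen peroxide, OO
Why: Algar–Flynn–Oyamada oxidative cyclisation closes the pyranone ring through the only free phenol and installs the 3-OH under basic conditions that keep every MOM and benzyl ether.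

Step 10
Reactants: 12 the 3-hydroxyflavone
Product: 13 2-[4-(benzyloxy)-2,5-bis(methoxymethoxy)phenyl]-3-methoxy-5,7-bis(methoxymethoxy)-6-methyl-4H-chromen-4-one
Conditions: MeI (3 equiv), K2CO3 (3 equiv), acetone, reflux
Reagents that add atoms: iodomethane, CI
Why: Williamson O-methylation of the only free hydroxyl installs the methyl ether that the target keeps.

Step 11
Reactants: 13 the benzyl ether
Product: 14 2-[4-hydroxy-2,5-bis(methoxymethoxy)phenyl]-3-methoxy-5,7-bis(methoxymethoxy)-6-methyl-4H-chromen-4-one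
Conditions: H2 (1 atm), 10% Pd/C, EtOAc/THF, rt
Reagents that add atoms: none
Why: Hydrogenolysis of the single aryl benzyl ether; the tetrasubstituted, methoxy-bearing C2=C3 of the chromone and the MOM ethers are inert.

Step 12
Reactants: 14 the flavone phenol
Product: 15 2-hydroxy-3,6-bis(methoxymethoxy)-5-[3-methoxy-5,7-bis(methoxymethoxy)-6-methyl-4-oxo-4H-chromen-2-yl]benzaldehyde
Conditions: MgCl2 (3 equiv), Et3N (6 equiv), (CH2O)n (10 equiv), MeCN, reflux
Reagents that add atoms: paraformaldehyde (as formaldehyde), C=O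
Why: Casiraghi–Skattebøl ortho-formylation acts only ortho to a free phenol, and the one open ortho position is the carbon that becomes C3a; loss of the peri 5-O-MOM group here would be harmless.

Step 13
Reactants: 15 the salicylaldehyde; 16 1-bromo-4-(methoxymethoxy)benzene
Product: 18 2-{4-hydroxy-3-[hydroxy(4-(methoxymethoxy)phenyl)methyl]-2,5-bis(methoxymethoxy)phenyl}-3-methoxy-5,7-bis(methoxymethoxy)-6-methyl-4H-chromen-4-one (racemic), via Grignard reagent 17 (not isolated)
Conditions: 16, Mg, THF, rt (forms 17); 17 (2.5 equiv) added to 15, THF, -78 to -20 °C; aq. NH4Cl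
Reagents that add atoms: none
Why: Grignard addition to the aldehyde (first equivalent deprotonates the phenol) is much faster at low temperature than attack on the hindered vinylogous-ester carbonyl of the chromone; the carbinol stereocentre is erased in step 19.

Step 14
Reactants: 18 the o-hydroxybenzhydrol
Product: 19 2-{4-hydroxy-2,5-bis(methoxymethoxy)-3-[(4-(methoxymethoxy)phenyl)(4-methylbenzenesulfonyl)methyl]phenyl}-3-methoxy-5,7-bis(methoxymethoxy)-6-methyl-4H-chromen-4-one (racemic)
Conditions: p-TolSO2H (2 equiv), 4 Å MS, CH2Cl2, rt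
Reagents that add atoms: p-toluenesulfinic acid, Cc1ccc(cc1)S(=O)O
Why: SN1-type exchange of the doubly activated benzhydryl hydroxyl for sulfinate (S-attack) gives the standard bench-stable, base-triggered o-quinone methide precursor.

Step 15
Reactants: 20 methyl 3,5-dihydroxybenzoate
Product: 21 methyl 3,5-bis(methoxymethoxy)benzoate
Conditions: MOMCl (3 equiv), i-Pr2NEt (4 equiv), CH2Cl2, 0 °C to rt
Reagents that add atoms: chloromethyl methyl ether, COCCl
Why: Routine O-alkylation of both phenols with an acetal chloride.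

Step 16
Reactants: 21 methyl 3,5-bis(methoxymethoxy)benzoate
Product: 22 [3,5-bis(methoxymethoxy)phenyl]methanol
Conditions: LiAlH4 (1.2 equiv), THF, 0 °C; Fieser work-up
Reagents that add atoms: none
Why: Hydride reduction of the ester to the benzylic alcohol; acetals are inert.

Step 17
Reactants: 22 [3,5-bis(methoxymethoxy)phenyl]methanol
Product: 23 1-(bromomethyl)-3,5-bis(methoxymethoxy)benzene
Conditions: CBr4 (1.3 equiv), PPh3 (1.3 equiv), CH2Cl2, 0 °C
Reagents that add atoms: carbon tetrabromide, BrC(Br)(Br)Br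
Why: Appel bromination is neutral, so the acid-labile MOM ethers survive.

Step 18
Reactants: 23 1-(bromomethyl)-3,5-bis(methoxymethoxy)benzene; 24 (1R,4R,5R)-4,7,7-trimethyl-6-thiabicyclo[3.2.1]octane (isothiocineole)
Product: 25 (1R,4R,5R)-6-[3,5-bis(methoxymethoxy)benzyl]-4,7,7-trimethyl-6-thiabicyclo[3.2.1]octan-6-ium trifluoromethanesulfonate
Conditions: 24 (1.0 equiv), 23 (1.2 equiv), LiOTf (2 equiv), CH2Cl2/H2O, rt, 48 h
Reagents that add atoms: lithium trifluoromethanesulfonate, [Li+].[O-]S(=O)(=O)C(F)(F)F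
Why: S-alkylation of the sulfide by the benzylic bromide with anion exchange to the non-nucleophilic triflate; alkylation at the less hindered sulfur lone pair should give one diastereomer at sulfur.

Step 19
Reactants: 19 the racemic benzhydryl sulfone; 25 the chiral benzylsulfonium triflate
Product: 29 2-{(2S,3S)-2-[3,5-bis(methoxymethoxy)phenyl]-4,7-bis(methoxymethoxy)-3-[4-(methoxymethoxy)phenyl]-2,3-dihydro-1-benzofuran-5-yl}-3-methoxy-5,7-bis(methoxymethoxy)-6-methyl-4H-chromen-4-one, via o-quinone methide 26 (not isolated), via sulfonium ylide 27 (not isolated), via betaine 28 (not isolated)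
Conditions: 19 (1.0 equiv), 25 (1.5 equiv), Cs2CO3 (3.5 equiv), MeCN/CH2Cl2 (1:1), -20 °C to rt, argon; sulfide 24 recovered
Reagents that add atoms: none
Why: Proposed new method: Cs2CO3 deprotonates the phenol on C7a of 19 and sulfinate leaves to give the planar o-quinone methide 26 (O=C7a–C3a=C3, stabilised by the 4-alkoxyphenyl group on C3), while the same base reversibly forms benzylic ylide 27, whose carbon adds to the methide carbon (C2–C3 bond, rearomatisation) to give betaine 28; the phenoxide then displaces the sulfide in a 5-exo-tet SN2 closure (O1–C2 bond), the only ring formed. The closest known reaction types are the base-mediated [4+1] annulations of in situ o-quinone methides (from 2-(tosylmethyl)phenols) and of o-hydroxyphenyl p-quinone methides with carbonyl-stabilised sulfonium or ammonium ylides to trans-2,3-dihydrobenzofurans, and benzylidene transfer from isothiocineole benzylsulfonium ylides to aldehydes and imines; new here are an aryl-stabilised chiral ylide on a quinone methide and a methide without blocking groups. C2 is reagent-controlled: the ylide should react through one conformer and one open face, as in its epoxidations, and the invertive closure then gives 2S. C3 is set relative to C2 in the C–C bond-forming step, where an antiperiplanar approach keeps the two aryl groups apart and leads to the trans ring (3S), the cisoid betaine being slow to close because its aryl groups eclipse; both enantiomers of 19 pass through the same achiral 26, so the step is stereoconvergent. The step needs one oxygen to close and one acceptor to react: only the C7a oxygen is free (the oxygen flanking C3a on the other side and the 4-oxygen of the C3 aryl are MOM ethers, so no isomeric ring and no p-quinone methide can form), and the tetrasubstituted C2=C3 of the chromone is a poor acceptor next to the quinone methide.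

Step 20
Reactants: 29 the hepta-MOM ether
Product: 30 2-[(2S,3S)-2-(3,5-dihydroxyphenyl)-4,7-dihydroxy-3-(4-hydroxyphenyl)-2,3-dihydro-1-benzofuran-5-yl]-5,7-dihydroxy-3-methoxy-6-methyl-4H-chromen-4-one (CNP0218412.2)
Conditions: 3 M aq. HCl/MeOH/THF (1:4:2), 45 °C, degassed, argon
Reagents that add atoms: none
Why: Acid-catalysed acetal methanolysis removes all seven MOM groups, while the 3-methyl ether, the chromone and the trans-dihydrobenzofuran (no cation-stabilising para-oxygen on the C2 aryl) are inert to dilute HCl, so neither stereocentre is touched.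

## Compound list

1 | 2-methylbenzene-1,3-diol | Cc1c(O)cccc1O | starting material
2 | 1,3-bis(methoxymethoxy)-2-methylbenzene | Cc1c(OCOC)cccc1OCOC | intermediate
3 | 2-[3,5-bis(methoxymethoxy)-4-methylphenyl]-4,4,5,5-tetramethyl-1,3,2-dioxaborolane (not isolated) | Cc1c(OCOC)cc(cc1OCOC)B1OC(C)(C)C(C)(C)O1 | intermediate
4 | 3,5-bis(methoxymethoxy)-4-methylphenol | Cc1c(OCOC)cc(O)cc1OCOC | intermediate
5 | 6-hydroxy-2,4-bis(methoxymethoxy)-3-methylbenzaldehyde | Cc1c(OCOC)cc(O)c(C=O)c1OCOC | intermediate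
6 | 2-(1-hydroxyethyl)-3,5-bis(methoxymethoxy)-4-methylphenol (racemic) | Cc1c(OCOC)cc(O)c(C(C)O)c1OCOC | intermediate
7 | 1-[6-hydroxy-2,4-bis(methoxymethoxy)-3-methylphenyl]ethan-1-one | Cc1c(OCOC)cc(O)c(C(C)=O)c1OCOC | intermediate
8 | 2,4,5-trihydroxybenzaldehyde | O=Cc1cc(O)c(O)cc1O | starting material
9 | 4-(benzyloxy)-2,5-dihydroxybenzaldehyde | O=Cc1cc(O)c(OCc2ccccc2)cc1O | intermediate
10 | 4-(benzyloxy)-2,5-bis(methoxymethoxy)benzaldehyde | O=Cc1cc(OCOC)c(OCc2ccccc2)cc1OCOC | intermediate
11 | (E)-3-[4-(benzyloxy)-2,5-bis(methoxymethoxy)phenyl]-1-[6-hydroxy-2,4-bis(methoxymethoxy)-3-methylphenyl]prop-2-en-1-one | Cc1c(OCOC)cc(O)c(C(=O)/C=C/c2cc(OCOC)c(OCc3ccccc3)cc2OCOC)c1OCOC | intermediate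
12 | 2-[4-(benzyloxy)-2,5-bis(methoxymethoxy)phenyl]-3-hydroxy-5,7-bis(methoxymethoxy)-6-methyl-4H-chromen-4-one | Cc1c(OCOC)cc2oc(-c3cc(OCOC)c(OCc4ccccc4)cc3OCOC)c(O)c(=O)c2c1OCOC | intermediate
13 | 2-[4-(benzyloxy)-2,5-bis(methoxymethoxy)phenyl]-3-methoxy-5,7-bis(methoxymethoxy)-6-methyl-4H-chromen-4-one | Cc1c(OCOC)cc2oc(-c3cc(OCOC)c(OCc4ccccc4)cc3OCOC)c(OC)c(=O)c2c1OCOC | intermediate
14 | 2-[4-hydroxy-2,5-bis(methoxymethoxy)phenyl]-3-methoxy-5,7-bis(methoxymethoxy)-6-methyl-4H-chromen-4-one | Cc1c(OCOC)cc2oc(-c3cc(OCOC)c(O)cc3OCOC)c(OC)c(=O)c2c1OCOC | intermediate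
15 | 2-hydroxy-3,6-bis(methoxymethoxy)-5-[3-methoxy-5,7-bis(methoxymethoxy)-6-methyl-4-oxo-4H-chromen-2-yl]benzaldehyde | Cc1c(OCOC)cc2oc(-c3cc(OCOC)c(O)c(C=O)c3OCOC)c(OC)c(=O)c2c1OCOC | intermediate
16 | 1-bromo-4-(methoxymethoxy)benzene | COCOc1ccc(Br)cc1 | starting material
17 | [4-(methoxymethoxy)phenyl]magnesium bromide (not isolated) | COCOc1ccc([Mg]Br)cc1 | intermediate
18 | 2-{4-hydroxy-3-[hydroxy(4-(methoxymethoxy)phenyl)methyl]-2,5-bis(methoxymethoxy)phenyl}-3-methoxy-5,7-bis(methoxymethoxy)-6-methyl-4H-chromen-4-one (racemic) | Cc1c(OCOC)cc2oc(-c3cc(OCOC)c(O)c(C(O)c4ccc(OCOC)cc4)c3OCOC)c(OC)c(=O)c2c1OCOC | intermediate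
19 | 2-{4-hydroxy-2,5-bis(methoxymethoxy)-3-[(4-(methoxymethoxy)phenyl)(4-methylbenzenesulfonyl)methyl]phenyl}-3-methoxy-5,7-bis(methoxymethoxy)-6-methyl-4H-chromen-4-one (racemic) | Cc1c(OCOC)cc2oc(-c3cc(OCOC)c(O)c(C(c4ccc(OCOC)cc4)S(=O)(=O)c4ccc(C)cc4)c3OCOC)c(OC)c(=O)c2c1OCOC | intermediate
20 | methyl 3,5-dihydroxybenzoate | COC(=O)c1cc(O)cc(O)c1 | starting material
21 | methyl 3,5-bis(methoxymethoxy)benzoate | COC(=O)c1cc(OCOC)cc(OCOC)c1 | intermediate
22 | [3,5-bis(methoxymethoxy)phenyl]methanol | OCc1cc(OCOC)cc(OCOC)c1 | intermediate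
23 | 1-(bromomethyl)-3,5-bis(methoxymethoxy)benzene | BrCc1cc(OCOC)cc(OCOC)c1 | intermediate
24 | (1R,4R,5R)-4,7,7-trimethyl-6-thiabicyclo[3.2.1]octane (isothiocineole) | C[C@@H]1CC[C@@H]2C[C@H]1SC2(C)C | starting material
25 | (1R,4R,5R)-6-[3,5-bis(methoxymethoxy)benzyl]-4,7,7-trimethyl-6-thiabicyclo[3.2.1]octan-6-ium trifluoromethanesulfonate (configuration at sulfur not assigned) | C[C@@H]1CC[C@@H]2C[C@H]1[S+](Cc1cc(OCOC)cc(OCOC)c1)C2(C)C.[O-]S(=O)(=O)C(F)(F)F | intermediate
26 | 2-{2,5-bis(methoxymethoxy)-3-[4-(methoxymethoxy)benzylidene]-4-oxocyclohexa-1,5-dien-1-yl}-3-methoxy-5,7-bis(methoxymethoxy)-6-methyl-4H-chromen-4-one (o-quinone methide; C=C geometry not defined; not isolated) | COc1c(C2=C(OCOC)C(=Cc3ccc(OCOC)cc3)C(=O)C(OCOC)=C2)oc2cc(OCOC)c(C)c(OCOC)c2c1=O | intermediate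
27 | [3,5-bis(methoxymethoxy)phenyl][(1R,4R,5R)-4,7,7-trimethyl-6-thiabicyclo[3.2.1]octan-6-ium-6-yl]methanide (ylide; not isolated) | C[C@@H]1CC[C@@H]2C[C@H]1[S+]([CH-]c1cc(OCOC)cc(OCOC)c1)C2(C)C | intermediate
28 | betaine: phenoxide of the flavone B ring bearing the (1S,2R)-2-[3,5-bis(methoxymethoxy)phenyl]-1-[4-(methoxymethoxy)phenyl]-2-(isothiocineol-6-ium-6-yl)ethyl group (C–S carbon R, benzhydryl carbon S; not isolated) | COc1c(-c2cc(OCOC)c([O-])c(c2OCOC)[C@H](c2ccc(OCOC)cc2)[C@H](c2cc(OCOC)cc(OCOC)c2)[S+]2[C@@H]3C[C@@H](CC[C@H]3C)C2(C)C)oc2cc(OCOC)c(C)c(OCOC)c2c1=O | intermediate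
29 | 2-{(2S,3S)-2-[3,5-bis(methoxymethoxy)phenyl]-4,7-bis(methoxymethoxy)-3-[4-(methoxymethoxy)phenyl]-2,3-dihydro-1-benzofuran-5-yl}-3-methoxy-5,7-bis(methoxymethoxy)-6-methyl-4H-chromen-4-one | COc1c(-c2cc(OCOC)c3c(c2OCOC)[C@H](c2ccc(OCOC)cc2)[C@@H](c2cc(OCOC)cc(OCOC)c2)O3)oc2cc(OCOC)c(C)c(OCOC)c2c1=O | intermediate
30 | 2-[(2S,3S)-2-(3,5-dihydroxyphenyl)-4,7-dihydroxy-3-(4-hydroxyphenyl)-2,3-dihydro-1-benzofuran-5-yl]-5,7-dihydroxy-3-methoxy-6-methyl-4H-chromen-4-one | COc1c(-c2cc(O)c3c(c2O)[C@H](c2ccc(O)cc2)[C@@H](c2cc(O)cc(O)c2)O3)oc2cc(O)c(C)c(O)c2c1=O | target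

## Step count and risks

Total steps: 20. Longest linear sequence: 14 steps (1–5, 8–14, 19, 20).

**Step 19 (carries the label).** What may go wrong: poor facial discrimination at the methide carbon leading to the cis ring, benzyl transfer from the sulfonium salt to the phenoxide oxygen, and self-condensation of the ylide before the quinone methide has formed. Fallback with known chemistry and a different bond set (C3a–C3 by Friedel–Crafts, then O1–C2 by Mitsunobu), setting out from phenol 14 and bromide 23 and returning at 29. Bromide 23 and (1S,4S,5S)-isothiocineole would give, as in step 18, the enantiomeric salt (1S,4S,5S)-6-[3,5-bis(methoxymethoxy)benzyl]-4,7,7-trimethyl-6-thiabicyclo[3.2.1]octan-6-ium trifluoromethanesulfonate F1. Its ylide (KOH, MeCN/H2O 9:1, rt) would transfer the benzylidene to commercial 4-(methoxymethoxy)benzaldehyde to give (2S,3S)-2-[3,5-bis(methoxymethoxy)phenyl]-3-[4-(methoxymethoxy)phenyl]oxirane F2. F2 would be opened with inversion at its 4-alkoxybenzylic carbon by the carbon ortho to the free OH of 14 (hexafluoroisopropanol, 0 °C) to give 2-{4-hydroxy-3-[(1S,2R)-2-[3,5-bis(methoxymethoxy)phenyl]-2-hydroxy-1-[4-(methoxymethoxy)phenyl]ethyl]-2,5-bis(methoxymethoxy)phenyl}-3-methoxy-5,7-bis(methoxymethoxy)-6-methyl-4H-chromen-4-one F3. Mitsunobu closure (PPh3, DIAD, THF, 0 °C) with inversion at the carbinol carbon would then give 29; the two inversions on a trans-epoxide amount to syn addition across the stilbene, hence the trans (2S,3S) ring.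

**Step 12.** What may go wrong: slow or incomplete magnesium-templated formylation at a position flanked by a MOM ether on a phenoxide that is conjugated to the chromone, and chelation-assisted loss of MOM groups on prolonged heating. Fallback from 14, returning at 18 (steps 12 and 13 are bypassed): boron-templated ortho-hydroxyalkylation of 14 with 4-(methoxymethoxy)benzaldehyde and PhB(OH)2 (cat. EtCO2H, toluene, Dean–Stark) would give the benzodioxaborin 2-{5,8-bis(methoxymethoxy)-4-[4-(methoxymethoxy)phenyl]-2-phenyl-4H-1,3,2-benzodioxaborin-6-yl}-3-methoxy-5,7-bis(methoxymethoxy)-6-methyl-4H-chromen-4-one F4. Transesterification with propane-1,3-diol (THF, rt) would release carbinol 18.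

**Step 9.** What may go wrong: diversion to the aurone by 5-exo closure, which ortho-alkoxy groups on both rings favour, and peroxide degradation of the electron-rich aldehyde-derived ring. Fallback from 11, returning at 12: 6-endo oxa-Michael cyclisation (NaOAc, EtOH, reflux) would give the flavanone 2-[4-(benzyloxy)-2,5-bis(methoxymethoxy)phenyl]-5,7-bis(methoxymethoxy)-6-methylchroman-4-one F5 (racemic). Dehydrogenation (DDQ, dioxane, 100 °C) would give the flavone 2-[4-(benzyloxy)-2,5-bis(methoxymethoxy)phenyl]-5,7-bis(methoxymethoxy)-6-methyl-4H-chromen-4-one F6. Epoxidation of its C2=C3 bond with dimethyldioxirane (acetone/CH2Cl2, 0 °C) and opening of the epoxide on silica would give flavonol 12.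

## Further compounds

F1 | step 19 | (1S,4S,5S)-6-[3,5-bis(methoxymethoxy)benzyl]-4,7,7-trimethyl-6-thiabicyclo[3.2.1]octan-6-ium trifluoromethanesulfonate | C[C@H]1CC[C@H]2C[C@@H]1[S+](Cc1cc(OCOC)cc(OCOC)c1)C2(C)C.[O-]S(=O)(=O)C(F)(F)F
F2 | step 19 | (2S,3S)-2-[3,5-bis(methoxymethoxy)phenyl]-3-[4-(methoxymethoxy)phenyl]oxirane | COCOc1ccc(cc1)[C@@H]1O[C@H]1c1cc(OCOC)cc(OCOC)c1
F3 | step 19 | 2-{4-hydroxy-3-[(1S,2R)-2-[3,5-bis(methoxymethoxy)phenyl]-2-hydroxy-1-[4-(methoxymethoxy)phenyl]ethyl]-2,5-bis(methoxymethoxy)phenyl}-3-methoxy-5,7-bis(methoxymethoxy)-6-methyl-4H-chromen-4-one | COc1c(-c2cc(OCOC)c(O)c(c2OCOC)[C@H](c2ccc(OCOC)cc2)[C@H](c2cc(OCOC)cc(OCOC)c2)O)oc2cc(OCOC)c(C)c(OCOC)c2c1=O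
F4 | step 12 | 2-{5,8-bis(methoxymethoxy)-4-[4-(methoxymethoxy)phenyl]-2-phenyl-4H-1,3,2-benzodioxaborin-6-yl}-3-methoxy-5,7-bis(methoxymethoxy)-6-methyl-4H-chromen-4-one (racemic) | Cc1c(OCOC)cc2oc(-c3cc(OCOC)c4OB(c5ccccc5)OC(c5ccc(OCOC)cc5)c4c3OCOC)c(OC)c(=O)c2c1OCOC
F5 | step 9 | 2-[4-(benzyloxy)-2,5-bis(methoxymethoxy)phenyl]-5,7-bis(methoxymethoxy)-6-methylchroman-4-one (racemic) | Cc1c(OCOC)cc2OC(CC(=O)c2c1OCOC)c1cc(OCOC)c(OCc2ccccc2)cc1OCOC
F6 | step 9 | 2-[4-(benzyloxy)-2,5-bis(methoxymethoxy)phenyl]-5,7-bis(methoxymethoxy)-6-methyl-4H-chromen-4-one | Cc1c(OCOC)cc2oc(cc(=O)c2c1OCOC)-c1cc(OCOC)c(OCc2ccccc2)cc1OCOC
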